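**Retrosynthetic overview**

1. Feature: both arenes are meta-dioxygenated six-carbon rings. Ring A is a 3,5-dihydroxyphenyl ring (O on C3 and C5, side chain on C1) and ring C is a 2,4-dihydroxy-6-alkylbenzoate; each is a 5-alkylcyclohexane-1,3-dione at lower oxidation level, ring C keeping one carboxyl carbon.
2. The three ester C–O bonds are cut: the A-alcohol/unit B acyl bond (last, Steglich), the ring C side-chain O/unit D acyl bond (Steglich), and the hindered aryl ester by Mitsunobu displacement at the unit B carbinol carbon with inversion.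
3. Rings A and C come from one dione ester 8: aromatisation gives resorcylate 10, which is ring C as such and ring A after saponification–decarboxylation.
4. 8 arises by Michael–Claisen annulation of dimethyl malonate with (R)-enone 5, made in three steps from methyl (R)-3-hydroxybutanoate; this ester supplies three stereocentres, the fourth comes from the (S)-tert-butyl ester by inversion.
5. Ring order: one carbocycle is closed (step 4), aromatised (step 5), then divided between ring C and ring A.

Key step: step 4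

Remarks on the chemistry: the side-chain oxygen is carried as a 2-naphthylmethyl (NAP) ether because it must survive HBr at 80 °C and hot hydroxide, come off with DDQ beside aryl benzyl ethers, and fall with them in the final hydrogenolysis; 8 is drawn as the triketo tautomer although it is largely enolised; tert-butyl (S)-3-hydroxybutanoate and (S)-pent-4-en-2-ol are taken as commercial.

**Route**

Step 1
Reactants: 1 methyl (R)-3-hydroxybutanoate
Product: 2 methyl (R)-3-(naphthalen-2-ylmethoxy)butanoate
Conditions: 2-(bromomethyl)naphthalene (1.5 equiv), Ag2O (1.5 equiv), CH2Cl2, rt, dark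
Reagents that add atoms: 2-(bromomethyl)naphthalene, BrCc1ccc2ccccc2c1
Why: Silver-oxide-promoted Williamson etherification alkylates the hydroxyl without strong base, so the β-hydroxy ester should neither eliminate nor undergo retro-aldol cleavage, and the stereocentre is kept because its C–O bond is not broken.

Step 2
Reactants: 2 methyl (R)-3-(naphthalen-2-ylmethoxy)butanoate
Product: 3 (R)-3-(naphthalen-2-ylmethoxy)butanal
Conditions: i-Bu2AlH (1.1 equiv), CH2Cl2, −78 °C; MeOH, then aq. potassium sodium tartrate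
Reagents that add atoms: none
Why: Partial ester reduction with i-Bu2AlH at low temperature stops at the aluminium hemiacetal, which releases the aldehyde only on work-up.

Step 3
Reactants: 3 (R)-3-(naphthalen-2-ylmethoxy)butanal; 4 1-(triphenylphosphoranylidene)propan-2-one
Product: 5 (R,E)-6-(naphthalen-2-ylmethoxy)hept-3-en-2-one
Conditions: CH2Cl2, 40 °C
Reagents that add atoms: none
Why: Wittig olefination with a ketone-stabilised ylide should give mainly the E-enone, and the ylide is too weakly basic to eliminate the β-alkoxy group of 3.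

Step 4
Reactants: 5 (R,E)-6-(naphthalen-2-ylmethoxy)hept-3-en-2-one; 6 dimethyl malonate
Product: 8 methyl 6-[(R)-2-(naphthalen-2-ylmethoxy)propyl]-2,4-dioxocyclohexane-1-carboxylate (C1/C6 epimers; largely enolised), via Michael adduct 7 (not isolated)
Conditions: NaOMe (1.1 equiv), 6 (1.2 equiv), MeOH, 0 °C (slow addition of 5), then reflux; aq. HCl to pH 3
Reagents that add atoms: none
Why: The malonate anion (NaCH(CO2Me)2) adds to C4 of enone 5 in a Michael addition to give 7; proton transfer then puts a little enolate on the methyl ketone carbon, which attacks one malonate ester carbonyl, expels methoxide and ends as the enolate of the vinylogous acid 8, a final deprotonation that drives the sequence and uses up a full equivalent of base. The closest known reaction type is the malonate–enone Michael–Claisen annulation used for 5-alkylcyclohexane-1,3-diones on the way to 5-alkylresorcinols. The six-membered carbocycle closes in a 6-(enolexo)-exo-trig mode, and closure from the internal methylene enolate would need a four-membered ring, so it does not compete. The two new sp3 ring centres C1 and C6 form without control and need none because both become sp2 on aromatisation, while the (R)-carbinol centre lies outside the reacting array and carries no acidic hydrogen. The step needs conjugate addition to outrun deprotonation at C5 followed by vinylogous loss of the arylmethoxide; pre-forming the malonate anion with a small excess of malonate keeps free methoxide low, the nucleophile is soft, and an alkoxide is a poor leaving group.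

Step 5
Reactants: 8 methyl 6-[(R)-2-(naphthalen-2-ylmethoxy)propyl]-2,4-dioxocyclohexane-1-carboxylate
Product: 10 methyl 2,4-dihydroxy-6-[(R)-2-(naphthalen-2-ylmethoxy)propyl]benzoate, via 3-bromo dione 9 (not isolated)
Conditions: Br2 (1.0 equiv), DMF, 0 °C, then 80 °C; aq. Na2S2O3
Reagents that add atoms: none
Why: Halogenation–dehydrohalogenation aromatisation: the enolised β-diketone is brominated at C3 and, on warming in the HBr/DMF medium, loses HBr and tautomerises to the resorcinol with the ester retained, the arylmethyl ether being inert to these conditions.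

Step 6
Reactants: 10 methyl 2,4-dihydroxy-6-[(R)-2-(naphthalen-2-ylmethoxy)propyl]benzoate (one portion)
Product: 12 5-[(R)-2-(naphthalen-2-ylmethoxy)propyl]benzene-1,3-diol, via resorcylic acid 11 (not isolated)
Conditions: aq. NaOH (2.5 M), N2, reflux; then aq. HCl to pH 3, 60 °C
Reagents that add atoms: none
Why: Saponification followed by protodecarboxylation of the 2,4-dihydroxybenzoic acid, which loses CO2 readily by ipso-protonation of the electron-rich ring, while the arylmethyl ether tolerates hot alkali and dilute acid.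

Step 7
Reactants: 12 5-[(R)-2-(naphthalen-2-ylmethoxy)propyl]benzene-1,3-diol
Product: 13 5-[(R)-2-hydroxypropyl]benzene-1,3-diol
Conditions: H2 (1 atm), Pd/C (10%), EtOH, rt
Reagents that add atoms: none
Why: Catalytic hydrogenolysis cleaves the naphthylmethyl C–O bond and leaves the carbinol C–O bond, and thus the stereocentre, untouched.

Step 8
Reactants: 13 5-[(R)-2-hydroxypropyl]benzene-1,3-diol
Product: 14 (R)-1-[3,5-bis(benzyloxy)phenyl]propan-2-ol
Conditions: BnBr (2.2 equiv), K2CO3, acetone, reflux
Reagents that add atoms: benzyl bromide, BrCc1ccccc1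
Why: Williamson etherification in which carbonate deprotonates only the two phenols, so benzylation should be selective for the ring oxygens and leave the secondary alcohol free.

Step 9
Reactants: 10 methyl 2,4-dihydroxy-6-[(R)-2-(naphthalen-2-ylmethoxy)propyl]benzoate (second portion)
Product: 15 methyl 2,4-bis(benzyloxy)-6-[(R)-2-(naphthalen-2-ylmethoxy)propyl]benzoate
Conditions: BnBr (2.6 equiv), K2CO3, DMF, 60 °C
Reagents that add atoms: benzyl bromide, BrCc1ccccc1
Why: Williamson etherification of both phenols, the hydrogen-bonded C2 hydroxyl needing DMF and warming.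

Step 10
Reactants: 15 methyl 2,4-bis(benzyloxy)-6-[(R)-2-(naphthalen-2-ylmethoxy)propyl]benzoate
Product: 16 2,4-bis(benzyloxy)-6-[(R)-2-(naphthalen-2-ylmethoxy)propyl]benzoic acid
Conditions: KOH (10 equiv), DMSO/H2O 4:1, 90 °C; then aq. HCl
Reagents that add atoms: potassium hydroxide, [K+].[OH-]
Why: Saponification of the hindered benzoate by concentrated hydroxide in DMSO, conditions that benzyl and naphthylmethyl ethers withstand and under which no stereocentre is acidic.

Step 11
Reactants: 16 2,4-bis(benzyloxy)-6-[(R)-2-(naphthalen-2-ylmethoxy)propyl]benzoic acid; 17 tert-butyl (S)-3-hydroxybutanoate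
Product: 18 tert-butyl (R)-3-({2,4-bis(benzyloxy)-6-[(R)-2-(naphthalen-2-ylmethoxy)propyl]benzoyl}oxy)butanoate
Conditions: PPh3 (2.2 equiv), DIAD (2.2 equiv), 17 (2 equiv), toluene, 0 °C to rt
Reagents that add atoms: none
Why: Mitsunobu esterification: the carboxylate of 16, whose oxygens stay accessible although its carbonyl carbon is shielded, displaces the oxyphosphonium group of 17 by SN2, so the hindered ester forms without acyl activation and the unit B stereocentre is set as (R) by inversion of the (S)-alcohol.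

Step 12
Reactants: 18 tert-butyl (R)-3-({2,4-bis(benzyloxy)-6-[(R)-2-(naphthalen-2-ylmethoxy)propyl]benzoyl}oxy)butanoate
Product: 19 tert-butyl (R)-3-({2,4-bis(benzyloxy)-6-[(R)-2-hydroxypropyl]benzoyl}oxy)butanoate
Conditions: DDQ (1.5 equiv), CH2Cl2/aq. NaH2PO4–Na2HPO4 buffer (pH 7) 10:1, 0 °C to rt
Reagents that add atoms: none
Why: Oxidative cleavage of the naphthylmethyl ether by DDQ (hydride abstraction to an oxocarbenium ion that water hydrolyses) should spare the benzyl ethers on the ester-deactivated ring and both esters, and the neutral medium keeps the freed hydroxyl from lactonising onto the aryl ester.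

Step 13
Reactants: 2 methyl (R)-3-(naphthalen-2-ylmethoxy)butanoate
Product: 20 (R)-3-(naphthalen-2-ylmethoxy)butanoic acid
Conditions: LiOH·H2O (2 equiv), THF/H2O 3:1, 0 °C to rt; then aq. HCl to pH 3
Reagents that add atoms: lithium hydroxide, [Li+].[OH-]
Why: Saponification with LiOH at or below room temperature is mild enough not to eliminate the β-alkoxy group.

Step 14
Reactants: 19 tert-butyl (R)-3-({2,4-bis(benzyloxy)-6-[(R)-2-hydroxypropyl]benzoyl}oxy)butanoate; 20 (R)-3-(naphthalen-2-ylmethoxy)butanoic acid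
Product: 21 tert-butyl (R)-3-({2,4-bis(benzyloxy)-6-[(R)-2-{[(R)-3-(naphthalen-2-ylmethoxy)butanoyl]oxy}propyl]benzoyl}oxy)butanoate
Conditions: DCC (1.5 equiv), DMAP (0.3 equiv), 20 (1.5 equiv), CH2Cl2, 0 °C to rt
Reagents that add atoms: none
Why: Steglich esterification (carbodiimide activation, DMAP acyl transfer) of the secondary alcohol with an unhindered aliphatic acid, touching no stereocentre.

Step 15
Reactants: 21 tert-butyl (R)-3-({2,4-bis(benzyloxy)-6-[(R)-2-{[(R)-3-(naphthalen-2-ylmethoxy)butanoyl]oxy}propyl]benzoyl}oxy)butanoate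
Product: 22 (R)-3-({2,4-bis(benzyloxy)-6-[(R)-2-{[(R)-3-(naphthalen-2-ylmethoxy)butanoyl]oxy}propyl]benzoyl}oxy)butanoic acid
Conditions: 85% aq. H3PO4 (10 equiv), toluene, 40 °C
Reagents that add atoms: none
Why: Acidolysis of the tert-butyl ester by alkyl–oxygen cleavage (loss of isobutene) needs neither nucleophile nor base, so it should spare the other esters, the β-acyloxy motif and the arylmethyl ethers.

Step 16
Reactants: 22 (R)-3-({2,4-bis(benzyloxy)-6-[(R)-2-{[(R)-3-(naphthalen-2-ylmethoxy)butanoyl]oxy}propyl]benzoyl}oxy)butanoic acid; 14 (R)-1-[3,5-bis(benzyloxy)phenyl]propan-2-ol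
Product: 23 fully protected tetraester, (R)-1-[3,5-bis(benzyloxy)phenyl]propan-2-yl (R)-3-({2,4-bis(benzyloxy)-6-[(R)-2-{[(R)-3-(naphthalen-2-ylmethoxy)butanoyl]oxy}propyl]benzoyl}oxy)butanoate
Conditions: DCC (1.3 equiv), DMAP (0.1 equiv), 14 (1.1 equiv), CH2Cl2, −10 °C to rt
Reagents that add atoms: none
Why: Steglich esterification run cold with little DMAP, so that the activated β-acyloxy acid should acylate alcohol 14 faster than it eliminates to a crotonate.

Step 17
Reactants: 23 fully protected tetraester
Product: 24 Hansforester J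
Conditions: H2 (1 atm), Pd/C (10%), EtOAc/EtOH 1:1, rt
Reagents that add atoms: none
Why: Catalytic hydrogenolysis removes the four benzyl ethers and the naphthylmethyl ether, while the three esters, none benzylic at oxygen, stay intact.

**Compound list**

1 | methyl (R)-3-hydroxybutanoate | C[C@@H](O)CC(=O)OC | starting material
2 | methyl (R)-3-(naphthalen-2-ylmethoxy)butanoate | C[C@@H](OCc1ccc2ccccc2c1)CC(=O)OC | intermediate
3 | (R)-3-(naphthalen-2-ylmethoxy)butanal | C[C@@H](OCc1ccc2ccccc2c1)CC=O | intermediate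
4 | 1-(triphenylphosphoranylidene)propan-2-one | CC(=O)C=P(c1ccccc1)(c1ccccc1)c1ccccc1 | starting material
5 | (R,E)-6-(naphthalen-2-ylmethoxy)hept-3-en-2-one | CC(=O)/C=C/C[C@@H](C)OCc1ccc2ccccc2c1 | intermediate
6 | dimethyl malonate | COC(=O)CC(=O)OC | starting material
7 | dimethyl 2-[(6R)-6-(naphthalen-2-ylmethoxy)-2-oxoheptan-4-yl]propanedioate (C4 epimers; not isolated) | COC(=O)C(C(=O)OC)C(CC(C)=O)C[C@@H](C)OCc1ccc2ccccc2c1 | intermediate
8 | methyl 6-[(R)-2-(naphthalen-2-ylmethoxy)propyl]-2,4-dioxocyclohexane-1-carboxylate (C1/C6 epimers) | COC(=O)C1C(C[C@@H](C)OCc2ccc3ccccc3c2)CC(=O)CC1=O | intermediate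
9 | methyl 3-bromo-6-[(R)-2-(naphthalen-2-ylmethoxy)propyl]-2,4-dioxocyclohexane-1-carboxylate (not isolated) | COC(=O)C1C(C[C@@H](C)OCc2ccc3ccccc3c2)CC(=O)C(Br)C1=O | intermediate
10 | methyl 2,4-dihydroxy-6-[(R)-2-(naphthalen-2-ylmethoxy)propyl]benzoate | COC(=O)c1c(O)cc(O)cc1C[C@@H](C)OCc1ccc2ccccc2c1 | intermediate
11 | 2,4-dihydroxy-6-[(R)-2-(naphthalen-2-ylmethoxy)propyl]benzoic acid (not isolated) | OC(=O)c1c(O)cc(O)cc1C[C@@H](C)OCc1ccc2ccccc2c1 | intermediate
12 | 5-[(R)-2-(naphthalen-2-ylmethoxy)propyl]benzene-1,3-diol | Oc1cc(O)cc(C[C@@H](C)OCc2ccc3ccccc3c2)c1 | intermediate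
13 | 5-[(R)-2-hydroxypropyl]benzene-1,3-diol | Oc1cc(O)cc(C[C@@H](C)O)c1 | intermediate
14 | (R)-1-[3,5-bis(benzyloxy)phenyl]propan-2-ol | C[C@H](Cc1cc(OCc2ccccc2)cc(OCc2ccccc2)c1)O | intermediate
15 | methyl 2,4-bis(benzyloxy)-6-[(R)-2-(naphthalen-2-ylmethoxy)propyl]benzoate | COC(=O)c1c(OCc2ccccc2)cc(OCc2ccccc2)cc1C[C@@H](C)OCc1ccc2ccccc2c1 | intermediate
16 | 2,4-bis(benzyloxy)-6-[(R)-2-(naphthalen-2-ylmethoxy)propyl]benzoic acid | OC(=O)c1c(OCc2ccccc2)cc(OCc2ccccc2)cc1C[C@@H](C)OCc1ccc2ccccc2c1 | intermediate
17 | tert-butyl (S)-3-hydroxybutanoate | C[C@H](O)CC(=O)OC(C)(C)C | starting material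
18 | tert-butyl (R)-3-({2,4-bis(benzyloxy)-6-[(R)-2-(naphthalen-2-ylmethoxy)propyl]benzoyl}oxy)butanoate | CC(C)(C)OC(=O)C[C@@H](C)OC(=O)c1c(OCc2ccccc2)cc(OCc2ccccc2)cc1C[C@@H](C)OCc1ccc2ccccc2c1 | intermediate
19 | tert-butyl (R)-3-({2,4-bis(benzyloxy)-6-[(R)-2-hydroxypropyl]benzoyl}oxy)butanoate | CC(C)(C)OC(=O)C[C@@H](C)OC(=O)c1c(OCc2ccccc2)cc(OCc2ccccc2)cc1C[C@@H](C)O | intermediate
20 | (R)-3-(naphthalen-2-ylmethoxy)butanoic acid | C[C@@H](OCc1ccc2ccccc2c1)CC(=O)O | intermediate
21 | tert-butyl (R)-3-({2,4-bis(benzyloxy)-6-[(R)-2-{[(R)-3-(naphthalen-2-ylmethoxy)butanoyl]oxy}propyl]benzoyl}oxy)butanoate | CC(C)(C)OC(=O)C[C@@H](C)OC(=O)c1c(OCc2ccccc2)cc(OCc2ccccc2)cc1C[C@@H](C)OC(=O)C[C@@H](C)OCc1ccc2ccccc2c1 | intermediate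
22 | (R)-3-({2,4-bis(benzyloxy)-6-[(R)-2-{[(R)-3-(naphthalen-2-ylmethoxy)butanoyl]oxy}propyl]benzoyl}oxy)butanoic acid | OC(=O)C[C@@H](C)OC(=O)c1c(OCc2ccccc2)cc(OCc2ccccc2)cc1C[C@@H](C)OC(=O)C[C@@H](C)OCc1ccc2ccccc2c1 | intermediate
23 | (R)-1-[3,5-bis(benzyloxy)phenyl]propan-2-yl (R)-3-({2,4-bis(benzyloxy)-6-[(R)-2-{[(R)-3-(naphthalen-2-ylmethoxy)butanoyl]oxy}propyl]benzoyl}oxy)butanoate | C[C@H](Cc1cc(OCc2ccccc2)cc(OCc2ccccc2)c1)OC(=O)C[C@@H](C)OC(=O)c1c(OCc2ccccc2)cc(OCc2ccccc2)cc1C[C@@H](C)OC(=O)C[C@@H](C)OCc1ccc2ccccc2c1 | intermediate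
24 | Hansforester J | C[C@H](Cc1cc(O)cc(O)c1)OC(=O)C[C@@H](C)OC(=O)c1c(O)cc(O)cc1C[C@@H](C)OC(=O)C[C@@H](C)O | target

**Step count**

Total: 17 steps. Longest linear sequence: 13 steps (steps 1–5, 9–12, 14–17).

**Steps most likely to fail**

1. Step 11 (Mitsunobu esterification). The oxyphosphonium ion of the β-hydroxy ester may lose a proton next to its ester and eliminate to the crotonate faster than the hindered carboxylate displaces it, so reagents are consumed and little ester forms. The fallback sets out from acid 16 and uses an alcohol with no acidic hydrogen beside the activated carbon. Mitsunobu reaction with (S)-pent-4-en-2-ol (PPh3, DIAD, toluene) should give, with the same inversion, (R)-pent-4-en-2-yl 2,4-bis(benzyloxy)-6-[(R)-2-(naphthalen-2-ylmethoxy)propyl]benzoate F1. DDQ would then free the side-chain hydroxyl to give (R)-pent-4-en-2-yl 2,4-bis(benzyloxy)-6-[(R)-2-hydroxypropyl]benzoate F2, and acid 20 (DCC, DMAP) would acylate it to (R)-pent-4-en-2-yl 2,4-bis(benzyloxy)-6-[(R)-2-{[(R)-3-(naphthalen-2-ylmethoxy)butanoyl]oxy}propyl]benzoate F3. The terminal alkene serves as the masked carboxyl of unit B: Lemieux–Johnson cleavage (OsO4 cat., NaIO4, 2,6-lutidine, dioxane/H2O) should give (R)-4-oxobutan-2-yl 2,4-bis(benzyloxy)-6-[(R)-2-{[(R)-3-(naphthalen-2-ylmethoxy)butanoyl]oxy}propyl]benzoate F4, and Pinnick oxidation (NaClO2, NaH2PO4, 2-methylbut-2-ene, t-BuOH/H2O) would deliver acid 22, where the route is rejoined.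

2. Step 5 (aromatisation). Bromination may not stop after one equivalent, because the resorcinol ring that forms is itself readily brominated, and dehydrobromination may stay incomplete, so mixtures of ring-brominated and non-aromatised material result. The fallback sets out from 8 and makes the over-bromination deliberate. Excess Br2 (3.1 equiv, DMF, 0 °C to 60 °C) should carry all material to methyl 3,5-dibromo-2,4-dihydroxy-6-[(R)-2-(naphthalen-2-ylmethoxy)propyl]benzoate F5. Homogeneous hydrodebromination (Pd(PPh3)4 cat., HCO2Na, DMF, 80 °C), which uses no hydrogen gas or metal surface and so should leave the arylmethyl ether alone, would then give 10, where the route is rejoined.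

3. Step 4 (Michael–Claisen annulation). Deprotonation of the enone at C5 with vinylogous loss of the arylmethoxide, or reversal of the conjugate addition before ring closure, may outrun the annulation. The fallback sets out from aldehyde 3 and exchanges the roles of the two partners. Wittig olefination with methyl (triphenylphosphoranylidene)acetate should give methyl (R,E)-5-(naphthalen-2-ylmethoxy)hex-2-enoate F6, an acceptor that is much harder to deprotonate at its γ-carbon. Methyl acetoacetate and NaOMe (1.1 equiv, MeOH, reflux) would add to it to give dimethyl 2-acetyl-3-[(R)-2-(naphthalen-2-ylmethoxy)propyl]pentanedioate F7 (not isolated), whose acetyl methyl enolate closes onto the distal ester to give the same dione ester 8, where the route is rejoined.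

**Further compounds**

F1 | step 11 | (R)-pent-4-en-2-yl 2,4-bis(benzyloxy)-6-[(R)-2-(naphthalen-2-ylmethoxy)propyl]benzoate | C=CC[C@@H](C)OC(=O)c1c(OCc2ccccc2)cc(OCc2ccccc2)cc1C[C@@H](C)OCc1ccc2ccccc2c1
F2 | step 11 | (R)-pent-4-en-2-yl 2,4-bis(benzyloxy)-6-[(R)-2-hydroxypropyl]benzoate | C=CC[C@@H](C)OC(=O)c1c(OCc2ccccc2)cc(OCc2ccccc2)cc1C[C@@H](C)O
F3 | step 11 | (R)-pent-4-en-2-yl 2,4-bis(benzyloxy)-6-[(R)-2-{[(R)-3-(naphthalen-2-ylmethoxy)butanoyl]oxy}propyl]benzoate | C=CC[C@@H](C)OC(=O)c1c(OCc2ccccc2)cc(OCc2ccccc2)cc1C[C@@H](C)OC(=O)C[C@@H](C)OCc1ccc2ccccc2c1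
F4 | step 11 | (R)-4-oxobutan-2-yl 2,4-bis(benzyloxy)-6-[(R)-2-{[(R)-3-(naphthalen-2-ylmethoxy)butanoyl]oxy}propyl]benzoate | O=CC[C@@H](C)OC(=O)c1c(OCc2ccccc2)cc(OCc2ccccc2)cc1C[C@@H](C)OC(=O)C[C@@H](C)OCc1ccc2ccccc2c1
F5 | step 5 | methyl 3,5-dibromo-2,4-dihydroxy-6-[(R)-2-(naphthalen-2-ylmethoxy)propyl]benzoate | COC(=O)c1c(O)c(Br)c(O)c(Br)c1C[C@@H](C)OCc1ccc2ccccc2c1
F6 | step 4 | methyl (R,E)-5-(naphthalen-2-ylmethoxy)hex-2-enoate | COC(=O)/C=C/C[C@@H](C)OCc1ccc2ccccc2c1
F7 | step 4 | dimethyl 2-acetyl-3-[(R)-2-(naphthalen-2-ylmethoxy)propyl]pentanedioate | COC(=O)CC(C[C@@H](C)OCc1ccc2ccccc2c1)C(C(C)=O)C(=O)OC
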